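**Retrosynthetic overview**

1. Abietane numbering is used in the text: ring A = C1–C5 + C10, ring B = C5–C10, C14 = carboxyl carbon on C8, C18 = carboxyl carbon on C4, side chain = C11–C13 + isopropyl. Target 22 comes from di-tert-butyl ester dioxolane 21 by one acidic global deprotection.
2. 21 comes from monocyclic acetate 19. Ring B is closed at the hindered C9–C10 bond by a hydrogen-atom-transfer radical 6-endo cyclisation with loss of a C7 acetate. This sets quaternary C10, C9, the trans ring fusion and the C7=C8 enoate in one operation.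
3. Enabling feature: in ring B the C14 carboxyl sits on C8 of the C7=C8 double bond. C9 is therefore the β-carbon of an acrylate next to the methyl-bearing quaternary C10, which is a tertiary radical available from a C1=C10 alkene of ring A. Allylic C7 can carry a leaving group that returns the double bond.
4. 19 comes from a C7–C8 union of ring A aldehyde 9 (eleven skeletal carbons) with ynoate 16 (nine) by hydroalumination/aldol addition, which fixes the Z enoate geometry.
5. Ring order: ring A first, ring B last. In ring A an asymmetric Michael addition sets C4, an aldol condensation closes the ring, and a CBS carbinol at C1 is relayed to C5 by a Claisen rearrangement.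

Key step: step 11

Assumption: asymmetric induction in step 2 is expected from the behaviour of α-alkyl β-keto esters with this catalyst family. The catalyst is defined as the pseudoenantiomer that gives the (R)-aldehyde in a test run.

**Route**

Step 1
Reactants: 1 tert-butyl propanoate
Product: 3 tert-butyl 2-methyl-3-oxopropanoate, via lithium enolate 2 (not isolated)
Conditions: LiN(i-Pr)2 (LDA), THF, −78 °C; HCO2Et, −78 to 0 °C; aq NH4Cl
Reagents that add atoms: ethyl formate, CCOC=O
Why: Crossed Claisen condensation (C-formylation) of the ester enolate with a non-enolisable formate should be driven by formation of the stabilised enolate of 3, and the α-carbon stays enolisable, so no lasting stereocentre is formed.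

Step 2
Reactants: 3 tert-butyl 2-methyl-3-oxopropanoate; 4 pent-1-en-3-one
Product: 5 tert-butyl (2R)-2-formyl-2-methyl-5-oxoheptanoate
Conditions: quinidine- or quinine-derived 6'-hydroxy-9-O-(9-phenanthryl) cinchona catalyst (10 mol %, pseudoenantiomer giving 2R), CH2Cl2, −20 °C
Reagents that add atoms: none
Why: In this bifunctional cinchona-catalysed Michael addition of an α-substituted 1,3-dicarbonyl donor to a vinyl ketone, the quinuclidine deprotonates 3 and the 6'-OH binds 4, so one enolate face is alkylated and quaternary C4 is set as R.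

Step 3
Reactants: 5 tert-butyl (2R)-2-formyl-2-methyl-5-oxoheptanoate
Product: 6 tert-butyl (1R)-1,3-dimethyl-4-oxocyclohex-2-ene-1-carboxylate
Conditions: pyrrolidine (20 mol %), AcOH (20 mol %), toluene, 60 °C
Reagents that add atoms: none
Why: In this intramolecular aldol condensation (second half of a Robinson annulation) through the ketone enamine, only attack of C10 on the non-enolisable aldehyde C5 gives a six-membered ring, the mild amine/acid pair avoids deformylation, and C4 is untouched.

Step 4
Reactants: 6 tert-butyl (1R)-1,3-dimethyl-4-oxocyclohex-2-ene-1-carboxylate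
Product: 7 tert-butyl (1R,4R)-4-hydroxy-1,3-dimethylcyclohex-2-ene-1-carboxylate
Conditions: (S)-2-methyl-CBS-oxazaborolidine (15 mol %), BH3·SMe2, THF, −30 °C; aq work-up
Reagents that add atoms: none
Why: In the Corey–Bakshi–Shibata reduction, catalyst-controlled 1,2-hydride delivery with the 2-methylalkenyl arm as the large group should give the (R)-carbinol at C1, cis to the C4 methyl, and it turns any minor enantiomer of 6 into a separable diastereomer.

Step 5
Reactants: 7 tert-butyl (1R,4R)-4-hydroxy-1,3-dimethylcyclohex-2-ene-1-carboxylate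
Product: 9 tert-butyl (1R,2R)-1,3-dimethyl-2-(2-oxoethyl)cyclohex-3-ene-1-carboxylate, via allyl vinyl ether 8 (not isolated)
Conditions: n-BuOCH=CH2, Pd(OCOCF3)2 (5 mol %), 4,7-diphenyl-1,10-phenanthroline (5 mol %), Et3N, 75 °C; evaporate; xylenes, 140 °C
Reagents that add atoms: butyl vinyl ether, C=COCCCC
Why: Palladium-catalysed transfer vinylation is followed by a thermal Claisen [3,3] rearrangement that is suprafacial across the ring, so the C1–O configuration is relayed to the new C5–C6 bond (cis to the C4 methyl, trans to the ester) and the alkene moves to C1=C10.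

Step 6
Reactants: 10 3-methylbutan-2-one; 11 3-bromoprop-1-yne
Product: 13 2-methylhept-6-yn-3-one, via lithium enolate 12 (not isolated)
Conditions: LiN(i-Pr)2 (LDA), THF, −78 °C; 11, DMPU, −78 °C to rt
Reagents that add atoms: none
Why: Kinetic deprotonation at the methyl group of the methyl ketone and SN2 alkylation with a reactive propargylic bromide form no stereocentre.

Step 7
Reactants: 13 2-methylhept-6-yn-3-one
Product: 14 2-(but-3-yn-1-yl)-2-(propan-2-yl)-1,3-dioxolane
Conditions: HOCH2CH2OH, p-TsOH·H2O (cat.), toluene, reflux, Dean–Stark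
Reagents that add atoms: ethane-1,2-diol, OCCO
Why: Acid-catalysed ketalisation with azeotropic removal of water masks C13 against the hydride of step 9 and the enolate of step 11.

Step 8
Reactants: 14 2-(but-3-yn-1-yl)-2-(propan-2-yl)-1,3-dioxolane
Product: 16 tert-butyl 5-[2-(propan-2-yl)-1,3-dioxolan-2-yl]pent-2-ynoate, via lithium acetylide 15 (not isolated)
Conditions: n-BuLi, THF, −78 °C; Boc2O, −78 to 0 °C; aq NH4Cl
Reagents that add atoms: di-tert-butyl dicarbonate, CC(C)(C)OC(=O)OC(=O)OC(C)(C)C
Why: Deprotonation of the terminal alkyne and C-acylation of the acetylide with the dicarbonate is a standard entry to tert-butyl ynoates, and the ketal is inert to it.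

Step 9
Reactants: 16 tert-butyl 5-[2-(propan-2-yl)-1,3-dioxolan-2-yl]pent-2-ynoate; 9 tert-butyl (1R,2R)-1,3-dimethyl-2-(2-oxoethyl)cyclohex-3-ene-1-carboxylate
Product: 18 tert-butyl (1R,2R)-2-[(3Z)-3-(tert-butoxycarbonyl)-2-hydroxy-6-[2-(propan-2-yl)-1,3-dioxolan-2-yl]hex-3-en-1-yl]-1,3-dimethylcyclohex-3-ene-1-carboxylate (both C7 carbinol epimers), via vinylalane 17 (not isolated)
Conditions: i-Bu2AlH, HMPA, THF, 0 °C, then 16; then 9, 0 °C to rt; aq potassium sodium tartrate
Reagents that add atoms: none
Why: Syn hydroalumination of the ynoate (hydride to C9, aluminium to C8) and aldol-type addition of the vinylalane to the aldehyde is the vinylalumination route to β-substituted Morita–Baylis–Hillman adducts; C7 enters on the side of the C9 hydrogen, which fixes the Z geometry (C11 cis to the ester), and the C7 configuration is of no consequence.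

Step 10
Reactants: 18 the Z allylic alcohol of step 9
Product: 19 tert-butyl (1R,2R)-2-[(3Z)-2-acetoxy-3-(tert-butoxycarbonyl)-6-[2-(propan-2-yl)-1,3-dioxolan-2-yl]hex-3-en-1-yl]-1,3-dimethylcyclohex-3-ene-1-carboxylate (both C7 epimers)
Conditions: Ac2O, Et3N, DMAP (cat.), CH2Cl2, 0 °C to rt
Reagents that add atoms: acetic anhydride, CC(=O)OC(C)=O
Why: DMAP-catalysed acetylation of the secondary alcohol installs the leaving group and touches neither the stereocentres nor the alkene geometry.

Step 11
Reactants: 19 the Z allylic acetate of step 10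
Product: 21 di-tert-butyl (4R,5R,9R,10S)-13,13-(ethane-1,2-diyldioxy)-13,14-secoabiet-7-ene-14,18-dioate, via ester enolate 20 (not isolated)
Conditions: Fe(acac)3 (30 mol %), PhSiH3 (slow addition), degassed EtOH (0.01 M), 60 °C
Reagents that add atoms: none
Why: Proposed new method: an iron hydride formed from Fe(acac)3 and PhSiH3 transfers a hydrogen atom to C1 of the electron-rich C1=C10 alkene, the tertiary C10 radical adds to C9 of the enoate, the C8 radical is reduced by divalent iron to ester enolate 20, and 20 expels the C7 acetate (E1cB), so the C7=C8 enoate is returned in the same flask. The closest known reaction types are the iron-catalysed reductive olefin coupling (hydrogen-atom-transfer Giese cyclisation, also used to end radical polyene cyclisations on 2-alkyl enoates) and the radical addition–elimination on Morita–Baylis–Hillman acetates under photoredox conditions, and what is new is their merger in a ring closure. Ring B closes in the 6-endo-trig mode, because the 5-exo site C8 is fully substituted and is the polarity-mismatched α-carbon. C10 is controlled by C5: the tether is equatorial on ring A and reaches the radical along the equatorial trajectory, while the axial path is blocked by the axial C4 methyl, which should give the trans-decalin with an axial C10 methyl. C9 is controlled by the Z geometry of the enoate in a chair transition state, in which C11 (trans to C7) becomes equatorial and 9-H becomes α, and both C7 epimers converge. The step needs hydrogen atom transfer to the ring alkene and not to the enoate, which is secured by the electron-poor, trisubstituted and α-branched nature of the enoate, and the dioxolane keeps enolate 20 from an aldol reaction at C13.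

Step 12
Reactants: 21 the bicyclic di-tert-butyl ester dioxolane of step 11
Product: 22 (1R,4aS,5R,8aR)-1,4a-dimethyl-5-(4-methyl-3-oxopentyl)-1,2,3,4,4a,5,8,8a-octahydronaphthalene-1,6-dicarboxylic acid (target CNP0333046.1)
Conditions: CF3CO2H/CH2Cl2/H2O (10:10:1), 0 °C to rt
Reagents that add atoms: water, O
Why: Acidolysis of both tert-butyl esters (alkyl–oxygen cleavage, independent of the hindrance at C4) and hydrolysis of the dioxolane occur together, while the electron-poor C7=C8 alkene and the four non-epimerisable stereocentres should remain unchanged.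

**Compound list**

1 | tert-butyl propanoate | CCC(=O)OC(C)(C)C | starting material
2 | lithium enolate of tert-butyl propanoate | [Li+].CC=C([O-])OC(C)(C)C | intermediate
3 | tert-butyl 2-methyl-3-oxopropanoate (racemic; partly enolised) | CC(C=O)C(=O)OC(C)(C)C | intermediate
4 | pent-1-en-3-one | C=CC(=O)CC | starting material
5 | tert-butyl (2R)-2-formyl-2-methyl-5-oxoheptanoate | CCC(=O)CC[C@](C)(C=O)C(=O)OC(C)(C)C | intermediate
6 | tert-butyl (1R)-1,3-dimethyl-4-oxocyclohex-2-ene-1-carboxylate | O=C1CC[C@@](C)(C(=O)OC(C)(C)C)C=C1C | intermediate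
7 | tert-butyl (1R,4R)-4-hydroxy-1,3-dimethylcyclohex-2-ene-1-carboxylate (OH cis to the ring methyl at the quaternary carbon) | O[C@@H]1CC[C@@](C)(C(=O)OC(C)(C)C)C=C1C | intermediate
8 | tert-butyl (1R,4R)-4-(ethenyloxy)-1,3-dimethylcyclohex-2-ene-1-carboxylate | C=CO[C@@H]1CC[C@@](C)(C(=O)OC(C)(C)C)C=C1C | intermediate
9 | tert-butyl (1R,2R)-1,3-dimethyl-2-(2-oxoethyl)cyclohex-3-ene-1-carboxylate | O=CC[C@@H]1C(C)=CCC[C@@]1(C)C(=O)OC(C)(C)C | intermediate
10 | 3-methylbutan-2-one | CC(C)C(C)=O | starting material
11 | 3-bromoprop-1-yne | C#CCBr | starting material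
12 | kinetic lithium enolate of 3-methylbutan-2-one | [Li+].C=C([O-])C(C)C | intermediate
13 | 2-methylhept-6-yn-3-one | CC(C)C(=O)CCC#C | intermediate
14 | 2-(but-3-yn-1-yl)-2-(propan-2-yl)-1,3-dioxolane | CC(C)C1(CCC#C)OCCO1 | intermediate
15 | lithium acetylide of 14 | [Li+].[C-]#CCCC1(C(C)C)OCCO1 | intermediate
16 | tert-butyl 5-[2-(propan-2-yl)-1,3-dioxolan-2-yl]pent-2-ynoate | CC(C)C1(CCC#CC(=O)OC(C)(C)C)OCCO1 | intermediate
17 | tert-butyl 2-(diisobutylalumanyl)-5-[2-(propan-2-yl)-1,3-dioxolan-2-yl]pent-2-enoate (aluminium cis to the vinyl hydrogen) | CC(C)C1(CC/C=C(\C(=O)OC(C)(C)C)[Al](CC(C)C)CC(C)C)OCCO1 | intermediate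
18 | Z allylic alcohol (name in step 9; C7 epimers) | CC(C)C1(CC/C=C(\C(=O)OC(C)(C)C)C(O)C[C@@H]2C(C)=CCC[C@@]2(C)C(=O)OC(C)(C)C)OCCO1 | intermediate
19 | Z allylic acetate (name in step 10; C7 epimers) | CC(C)C1(CC/C=C(\C(=O)OC(C)(C)C)C(OC(C)=O)C[C@@H]2C(C)=CCC[C@@]2(C)C(=O)OC(C)(C)C)OCCO1 | intermediate
20 | bicyclic C8 ester enolate carrying the C7 acetate (iron-bound; drawn as the anion) | CC(C)C1(CC[C@H]2C(=C([O-])OC(C)(C)C)C(OC(C)=O)C[C@@H]3[C@]2(C)CCC[C@@]3(C)C(=O)OC(C)(C)C)OCCO1 | intermediate
21 | di-tert-butyl (4R,5R,9R,10S)-13,13-(ethane-1,2-diyldioxy)-13,14-secoabiet-7-ene-14,18-dioate (trans-decalin, 5α-H, 9α-H, 10β-methyl) | CC(C)C1(CC[C@H]2C(C(=O)OC(C)(C)C)=CC[C@@H]3[C@]2(C)CCC[C@@]3(C)C(=O)OC(C)(C)C)OCCO1 | intermediate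
22 | (4R,5R,9R,10S)-13-oxo-13,14-secoabiet-7-ene-14,18-dioic acid (CNP0333046.1) | CC(C)C(=O)CC[C@H]1C(C(=O)O)=CC[C@@H]2[C@]1(C)CCC[C@@]2(C)C(=O)O | target

**Step count**

Total step count: 12. Longest linear sequence: 9 (steps 1–5 and 9–12).

**Steps most likely to fail**

Step 11. Three processes may compete with the intended closure:
- The 6-endo closure onto the β-substituted enoate may be slower than quenching of the C10 radical, which would give net hydrogenation of the ring alkene.
- Hydrogen atom transfer may go to the enoate, which would cause reductive loss of acetate without ring closure.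
- Reversible hydrogen abstraction next to the radical may erode C5.

The fallback raises the electrophilicity of the acceptor by changing the oxidation level at C7, and it separates bond formation from elimination using known reactions only. It sets out from alcohol 18. Oxidation with Dess–Martin periodinane should give the doubly activated Z 2-alkylidene-3-oxo ester F1, which is used at once. The known iron-catalysed reductive olefin coupling (Fe(acac)3, PhSiH3, EtOH, 60 °C) closes ring B to the bicyclic β-keto ester F2. NaBH4 in MeOH gives the β-hydroxy ester F3, MsCl/Et3N gives the mesylate F4, and DBU eliminates it to 21, where the route is rejoined.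

Step 2. Uncatalysed background addition of the strongly enolised formyl ester, poor facial discrimination between the small formyl group and the ester, and deformylation may all lower the enantiomeric purity. The fallback moves the source of absolute configuration from the C–C bond formation to the reduction. It sets out from 3 and 4. Et3N in CH2Cl2 gives the racemic keto aldehyde F5, and pyrrolidine/AcOH gives the racemic enone F6. The (S)-2-methyl-CBS-oxazaborolidine/BH3·SMe2 reduction then converts the two enantiomers into diastereomeric (4R)-carbinols, 7 and the (1S,4R)-carbinol F7. These are separated by chromatography, and the route is rejoined at 7.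

Step 9. Equilibration of the vinylalane through its aluminium allenolate may erode the alkene geometry, and leftover hydride may reduce aldehyde 9. The fallback replaces the transient aluminium species by an isolable, geometrically pure alkenyl halide. It sets out from ynoate 16. Syn hydrostannation with Bu3SnH under Pd(PPh3)4 catalysis (zerovalent palladium) gives the α-stannyl enoate F8, and I2 gives the α-iodo enoate F9, purified as one isomer. A Nozaki–Hiyama–Kishi coupling (CrCl2, NiCl2 cat., DMF) with aldehyde 9 gives 18, where the route is rejoined.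

**Further compounds**

F1 | step 11 | tert-butyl (1R,2R)-2-[(3Z)-3-(tert-butoxycarbonyl)-2-oxo-6-[2-(propan-2-yl)-1,3-dioxolan-2-yl]hex-3-en-1-yl]-1,3-dimethylcyclohex-3-ene-1-carboxylate | CC(C)C1(CC/C=C(\C(=O)OC(C)(C)C)C(=O)C[C@@H]2C(C)=CCC[C@@]2(C)C(=O)OC(C)(C)C)OCCO1
F2 | step 11 | 7-oxo-7,8-dihydro derivative of 21 (bicyclic β-keto ester; C4, C5, C9, C10 as in 21, C8 unassigned) | CC(C)C1(CC[C@H]2C(C(=O)OC(C)(C)C)C(=O)C[C@@H]3[C@]2(C)CCC[C@@]3(C)C(=O)OC(C)(C)C)OCCO1
F3 | step 11 | 7-hydroxy-7,8-dihydro derivative of 21 (β-hydroxy ester; C7 and C8 unassigned) | CC(C)C1(CC[C@H]2C(C(=O)OC(C)(C)C)C(O)C[C@@H]3[C@]2(C)CCC[C@@]3(C)C(=O)OC(C)(C)C)OCCO1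
F4 | step 11 | 7-methanesulfonyloxy-7,8-dihydro derivative of 21 | CC(C)C1(CC[C@H]2C(C(=O)OC(C)(C)C)C(OS(C)(=O)=O)C[C@@H]3[C@]2(C)CCC[C@@]3(C)C(=O)OC(C)(C)C)OCCO1
F5 | step 2 | racemic tert-butyl 2-formyl-2-methyl-5-oxoheptanoate | CCC(=O)CCC(C)(C=O)C(=O)OC(C)(C)C
F6 | step 2 | racemic tert-butyl 1,3-dimethyl-4-oxocyclohex-2-ene-1-carboxylate | O=C1CCC(C)(C(=O)OC(C)(C)C)C=C1C
F7 | step 2 | tert-butyl (1S,4R)-4-hydroxy-1,3-dimethylcyclohex-2-ene-1-carboxylate | O[C@@H]1CC[C@](C)(C(=O)OC(C)(C)C)C=C1C
F8 | step 9 | tert-butyl (2E)-5-[2-(propan-2-yl)-1,3-dioxolan-2-yl]-2-(tributylstannyl)pent-2-enoate | CC(C)C1(CC/C=C(\C(=O)OC(C)(C)C)[Sn](CCCC)(CCCC)CCCC)OCCO1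
F9 | step 9 | tert-butyl (2E)-2-iodo-5-[2-(propan-2-yl)-1,3-dioxolan-2-yl]pent-2-enoate | CC(C)C1(CC/C=C(\C(=O)OC(C)(C)C)I)OCCO1
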